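## Analysis of the target

The target 21 is a 1,2-di-O-acyl-sn-glycerol whose glycerol carbon C2 is S, whose sn-3 hydroxyl is free and whose two acyl groups are the same C18 residue. Numbered from the ester carbon C1, each chain holds a conjugated diyne (C4≡C5–C6≡C7), a trans oxirane at C8–C9 with the 8S,9S configuration, three methylenes (C10–C12), a 13Z,15Z diene and an ethyl end (C17–C18). There are five stereocentres, the glycerol carbon and the four oxirane carbons; the oxiranes lie far from the glycerol centre and cannot be controlled from it, so each oxirane pair must be set by a reagent and the glycerol centre is best taken from the chiral pool. The sensitive groups are the alkynyl oxiranes (acid, Lewis acids, soft nucleophiles attacking in the SN2′ sense), the Z,Z dienes (isomerisation, oxidants), the diynes (light, heat, copper with oxygen) and the 1,2-diacylglycerol itself, whose acyl groups migrate to the 1,3 positions under base, acid or on silica. The difficulty is a trans-disubstituted oxirane with no neighbouring hydroxyl to direct a reagent, together with the geometric purity of four Z alkenes and a final deprotection that must not move an acyl group. The strategy rests on one structural fact: C8 of the oxirane is bonded directly to C7 of the C6≡C7 alkyne. Oxygen transfer to a C8=C9 alkene conjugated to that alkyne can run stepwise through a propargylic radical at C8, which can turn about the C8–C9 bond before the ring closes, so an easily made Z enyne is funnelled to the trans oxirane. Because the two chains are identical, one epoxy alkyne serves twice.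

## Retrosynthetic reasoning

**21 to 20.** The last bond cut is the benzylic C–O bond of a 4-methoxybenzyl ether on the sn-3 oxygen. The free 1,2-diacylglycerol cannot be carried through any basic step without acyl migration, so it is unmasked last. The forward reaction has to be a neutral oxidative ether cleavage that leaves esters, oxiranes, diynes and dienes alone.

**20 to 19 and two molecules of 13.** Both C5–C6 bonds are cut, in the middle of each diyne. This divides the molecule into a glycerol template 19 carrying two bromoalkynes and two copies of one chiral fragment, the terminal alkyne 13. The forward reaction, a copper-catalysed bromoalkyne–alkyne coupling (Cadiot–Chodkiewicz), gives the unsymmetrical diyne directly. Cutting the ester C–O bonds instead would mean esterifying twice with an acid that already carries diyne, oxirane and diene; that order is held in reserve.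

**19 to 16 and 18; 16 to 15 to 14; 18 to 17.** The ester C–O bonds are cut on the simple bromoalkynoic acid 18, made from 17 by bromination of the alkyne C–H. The glycerol centre comes from 14, whose free hydroxyl corresponds in space to the sn-3 hydroxyl of 21. Protecting that hydroxyl (15) and hydrolysing the acetal (16) exposes exactly the two hydroxyls that are to be acylated.

**13 to 12.** The C–Si bond is cut. The silyl cap hides the acidic alkyne C–H during the strong-base step that precedes it and is removed just before the coupling.

**12 to 8 (through ylide 11) and 10.** The C13=C14 alkene is cut. This gives a non-stabilised ylide, the class with the best Z selectivity, and takes the C15=C16 alkene ready-made from the Z enal 10, obtained by oxidation of 9. Cutting C15=C16 instead would put a labile Z enal on the valuable fragment.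

**8 to 7 to 6.** The C–P bond and then the C–I bond are cut back to the chloride. A primary chloride is chosen as the spectator on the epoxidation substrate because it is inert to the oxidant and to palladium, yet can be activated later by halide exchange.

**6 to 5.** Both C–O bonds of the oxirane are cut, leading to the Z enyne 5. This is the key disconnection. The epoxidation is placed before the diene exists so that the oxidant meets a single alkene. The forward reaction has to select one enantioface and turn the cis alkene into the trans oxirane.

**5 to 3 and 4; 3 to 2 to 1.** The C7–C8 bond is cut (sp–sp2 coupling of vinyl iodide 3 with silylalkyne 4, with retention of geometry). The Z geometry of 3 comes from syn hydrogen transfer to iodoalkyne 2, which is the iodination product of 1.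

## Alternatives that were turned down

Alternative 1: The diene is disconnected at C12–C13, C14–C15 and C16–C17, and the oxirane is traced to an E allylic alcohol. In the forward key step lithium diethylcuprate A2 adds syn to two molecules of acetylene A3 to give lithium bis[(1Z,3Z)-hexa-1,3-dienyl]cuprate A4. The cuprate A4 is alkylated by the primary iodide tert-butyl{[(2E)-6-iodohex-2-en-1-yl]oxy}dimethylsilane A5 to give the trienyl silyl ether A1. Desilylation, Sharpless epoxidation, oxidation and one-carbon alkyne homologation would then lead to 13. In its favour, both Z alkenes arise from syn carbometalation starting at A2, so their geometry is fixed by mechanism and no labile Z enal is needed. The Ti(OiPr)4/diethyl tartrate epoxidation of an E allylic alcohol is also the most dependable way to a trans oxirane of predictable configuration. Against it, alkylation of alkenyl cuprates by unactivated primary iodides is sluggish and needs a toxic phosphoramide cosolvent and gaseous A3. The diene is then carried through a peroxide epoxidation, an oxidation to an epimerisable epoxy aldehyde and a homologation, and A5 needs several steps of its own. On diene geometry and on predictability of the oxirane configuration this alternative is stronger. The chosen strategy offers the alkynyl oxirane at the correct oxidation level in one catalytic step from 5, three steps from commercial material, and it keeps the diene away from every oxidant by installing it afterwards. The overall step counts are close.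

Alternative 2: Both C5–C6 bonds are disconnected at once. In the forward key step the bis(bromoalkyne) 19 couples with two equivalents of 13 under CuCl, NH2OH·HCl and n-BuNH2 to give the protected diacylglycerol A6, which is the same compound as 20. In its favour are maximal convergence, use of the identity of the two chains, formation of the diyne without handling a free diyne acid, and esterification on a simple acid. Against it as a strategy: the coupling creates no ring and no stereocentre, so it leaves open where the (S,S) alkynyl oxirane comes from, which is the real problem of this target. A double coupling also carries the risk of an incomplete second coupling and of amine attack on the esters. On convergence it is as strong as anything available, and it is adopted as step 14 of the chosen route. The chosen strategy adds the answer to the stereochemical problem.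

Alternative 3: The oxirane is disconnected at C8–C9 and C9–O. In the forward key step the ylide made from the C2-symmetric sulfonium salt A8 and a strong non-nucleophilic base adds to (5Z,7Z)-deca-5,7-dienal A9. The betaine closes to the trans oxirane A7 with release of the chiral sulfide, and desilylation of A7 would give 13. In its favour: a C–C bond, the ring and both stereocentres form in one convergent operation, the alkyne arrives attached, and no oxidant ever meets the diene. Against it: enantio- and diastereocontrol in sulfur ylide epoxidation depend on the reversibility of betaine formation, which is least predictable for a propargyl ylide with an unbranched aliphatic aldehyde. The ylide is also ambident (propargyl and allenyl forms, sigmatropic rearrangement), and the sulfur auxiliary is stoichiometric and must be made. The aldehyde A9 itself needs a multistep synthesis that still has to solve the Z,Z diene. On convergence and on sparing the diene this alternative is stronger. The chosen strategy offers a catalyst available in both mirror-image forms, a substrate class (cis enynes) with a mechanistic reason for trans closure, and a very short path to the substrate 5.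

Key step: step 4

Remark on the chemistry: the (R,R) catalyst is assigned by analogy with aryl-substituted cis alkenes, the alkynyl group taking the place of the aryl group; the mirror-image catalyst is equally available should the sense prove opposite. Pent-4-ynoic acid 17 is taken as a fifth commercial starting material.

## Route

Step 1
Reactants: 1 6-chlorohex-1-yne
Product: 2 6-chloro-1-iodohex-1-yne
Conditions: N-iodosuccinimide, AgNO3 (cat.), acetone, rt, dark
Reagents that add atoms: N-iodosuccinimide, O=C1CCC(=O)N1I
Why: Silver-catalysed electrophilic iodination of a terminal alkyne C–H through the silver acetylide is a standard route to 1-iodoalkynes; the primary chloride is inert.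

Step 2
Reactants: 2 6-chloro-1-iodohex-1-yne
Product: 3 (Z)-6-chloro-1-iodohex-1-ene
Conditions: 2-nitrobenzenesulfonyl hydrazide, Et3N, THF/i-PrOH, rt
Reagents that add atoms: none
Why: Diimide released from the sulfonyl hydrazide transfers two hydrogens syn through a cyclic transition state, so the iodoalkyne should give the Z vinyl iodide without cleavage of C–I or C–Cl; the vinyl iodide is reduced more slowly than the iodoalkyne (diimide cis-reduction).

Step 3
Reactants: 3 (Z)-6-chloro-1-iodohex-1-ene; 4 (triisopropylsilyl)acetylene
Product: 5 (Z)-(8-chlorooct-3-en-1-yn-1-yl)tri(propan-2-yl)silane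
Conditions: PdCl2(PPh3)2 (cat.), CuI (cat.), i-Pr2NH, THF, rt
Reagents that add atoms: none
Why: Sonogashira coupling of an alkenyl iodide at room temperature forms C7–C8 with retention of the Z geometry; the alkyl chloride does not add oxidatively to zerovalent palladium under these conditions.

Step 4
Reactants: 5 (Z)-(8-chlorooct-3-en-1-yn-1-yl)tri(propan-2-yl)silane
Product: 6 {[(2S,3S)-3-(4-chlorobutyl)oxiran-2-yl]ethynyl}tri(propan-2-yl)silane
Conditions: (R,R)-(salen)MnCl [salen = N,N′-bis(3,5-di-tert-butylsalicylidene)cyclohexane-1,2-diamine dianion, trivalent manganese] (5 mol%), 4-phenylpyridine N-oxide (25 mol%), aq. NaOCl buffered to pH 11.3 (Na2HPO4), CH2Cl2, 0 °C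
Reagents that add atoms: sodium hypochlorite, [Na+].[O-]Cl
Why: Hypochlorite oxidises the catalyst to the oxo complex of pentavalent manganese, with the N-oxide as axial ligand to stabilise it and speed turnover. Oxygen is transferred stepwise: the first C–O bond forms at C9 (oxirane C3), the alkene carbon remote from the alkyne, and leaves a propargylic, allenyl-delocalised radical at C8 (oxirane C2). This radical should live long enough to turn about the C8–C9 single bond, so that its collapse onto the manganese-bound oxygen (a 3-exo closure by homolytic substitution at oxygen, returning trivalent manganese) gives mainly the trans oxirane; the closest known reaction type is the (salen)MnCl-catalysed epoxidation of cis enynes, which gives trans alkynyl epoxides as main products. C9 is fixed in the first bond formation by the enantioface selection of the salen ligand (side-on approach of the cis alkene, the alkynyl group sitting where the aryl group of a cis styrene sits), which for the (R,R) ligand is expected to give 9S. C8 is fixed by the rotation and trans collapse and becomes 8S. The step needs chemoselectivity, trans over cis closure and enantioselectivity: the substrate has a single alkene, the alkyl chloride and the silylalkyne are inert to hypochlorite, the alkyne supplies the radical stabilisation that allows rotation, and the bulky triisopropylsilyl group disfavours cis closure. The minor cis epoxide should be removable by chromatography.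

Step 5
Reactants: 6 {[(2S,3S)-3-(4-chlorobutyl)oxiran-2-yl]ethynyl}tri(propan-2-yl)silane
Product: 7 {[(2S,3S)-3-(4-iodobutyl)oxiran-2-yl]ethynyl}tri(propan-2-yl)silane
Conditions: NaI, NaHCO3, acetone, reflux
Reagents that add atoms: sodium iodide, [Na+].[I-]
Why: Finkelstein exchange (SN2 at the primary carbon) is driven by precipitation of NaCl; under neutral, bicarbonate-buffered conditions iodide should not open the oxirane.

Step 6
Reactants: 7 {[(2S,3S)-3-(4-iodobutyl)oxiran-2-yl]ethynyl}tri(propan-2-yl)silane
Product: 8 triphenyl{4-[(2S,3S)-3-{[tri(propan-2-yl)silyl]ethynyl}oxiran-2-yl]butyl}phosphonium iodide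
Conditions: PPh3, MeCN, 75 °C
Reagents that add atoms: triphenylphosphine, c1ccc(cc1)P(c1ccccc1)c1ccccc1
Why: SN2 quaternisation of the phosphine by the primary iodide; neutral PPh3 does not open an unactivated oxirane at this temperature in the absence of acid.

Step 7
Reactants: 9 (Z)-pent-2-en-1-ol
Product: 10 (Z)-pent-2-enal
Conditions: Dess–Martin periodinane, NaHCO3, CH2Cl2, 0 °C; used at once without chromatography
Reagents that add atoms: none
Why: Dess–Martin oxidation under bicarbonate buffering is mild and non-acidic, so the Z geometry of the enal should be kept if the aldehyde is used immediately.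

Step 8
Reactants: 8 triphenyl{4-[(2S,3S)-3-{[tri(propan-2-yl)silyl]ethynyl}oxiran-2-yl]butyl}phosphonium iodide; 10 (Z)-pent-2-enal
Product: 12 {[(2S,3S)-3-[(4Z,6Z)-nona-4,6-dien-1-yl]oxiran-2-yl]ethynyl}tri(propan-2-yl)silane, via phosphonium ylide 11 (not isolated)
Conditions: NaN(SiMe3)2 (slightly less than 1 equiv), THF, −78 °C; then 10, −78 to −20 °C
Reagents that add atoms: none
Why: The Wittig reaction of a non-stabilised ylide under lithium-free conditions gives the Z alkene C13=C14 by kinetic control in oxaphosphetane formation. Carbonyl addition at −78 °C is much faster than isomerisation of the enal, so the C15=C16 geometry should be carried through. The silyl cap prevents acetylide formation, and the ylide is not expected to open the remote oxirane at this temperature.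

Step 9
Reactants: 12 {[(2S,3S)-3-[(4Z,6Z)-nona-4,6-dien-1-yl]oxiran-2-yl]ethynyl}tri(propan-2-yl)silane
Product: 13 (2S,3S)-2-ethynyl-3-[(4Z,6Z)-nona-4,6-dien-1-yl]oxirane
Conditions: Bu4NF, THF, 0 °C
Reagents that add atoms: none
Why: Fluoride attacks silicon and releases the acetylide, which is protonated on work-up (protodesilylation); oxirane and diene should be untouched at 0 °C.

Step 10
Reactants: 14 (S)-solketal
Product: 15 (4S)-4-{[(4-methoxyphenyl)methoxy]methyl}-2,2-dimethyl-1,3-dioxolane
Conditions: NaH, 4-MeOC6H4CH2Cl, Bu4NI (cat.), THF/DMF, 0 °C to rt
Reagents that add atoms: 4-methoxybenzyl chloride, COc1ccc(CCl)cc1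
Why: Williamson etherification of the primary alkoxide; the stereocentre is not involved.

Step 11
Reactants: 15 (4S)-4-{[(4-methoxyphenyl)methoxy]methyl}-2,2-dimethyl-1,3-dioxolane
Product: 16 (2R)-3-[(4-methoxyphenyl)methoxy]propane-1,2-diol
Conditions: AcOH/H2O 4:1, 40 °C
Reagents that add atoms: none
Why: Acid-catalysed acetal hydrolysis; the 4-methoxybenzyl ether survives dilute acetic acid and no bond to the stereocentre is broken (the descriptor changes only through the priority rules).

Step 12
Reactants: 17 pent-4-ynoic acid
Product: 18 5-bromopent-4-ynoic acid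
Conditions: Br2, KOH, H2O, 0 °C; then HCl to pH 2
Reagents that add atoms: bromine, BrBr
Why: Hypobromite bromination of a terminal alkyne in alkaline water replaces the acetylenic hydrogen; in strongly basic medium no electrophilic bromine species activates the triple bond, so bromolactonisation of the carboxylate should not compete.

Step 13
Reactants: 16 (2R)-3-[(4-methoxyphenyl)methoxy]propane-1,2-diol; 18 5-bromopent-4-ynoic acid (2.2 equiv)
Product: 19 (2S)-3-[(4-methoxyphenyl)methoxy]propane-1,2-diyl bis(5-bromopent-4-ynoate)
Conditions: DCC, DMAP (cat.), CH2Cl2, 0 °C to rt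
Reagents that add atoms: none
Why: Steglich esterification acylates both hydroxyls, so no acyl migration can arise; bromoalkynes are inert to carbodiimide and DMAP.

Step 14
Reactants: 19 (2S)-3-[(4-methoxyphenyl)methoxy]propane-1,2-diyl bis(5-bromopent-4-ynoate); 13 (2S,3S)-2-ethynyl-3-[(4Z,6Z)-nona-4,6-dien-1-yl]oxirane (2.3 equiv)
Product: 20 (2S)-3-[(4-methoxyphenyl)methoxy]propane-1,2-diyl bis{7-[(2S,3S)-3-[(4Z,6Z)-nona-4,6-dien-1-yl]oxiran-2-yl]hepta-4,6-diynoate}
Conditions: CuCl (cat.), NH2OH·HCl, n-BuNH2, Et2O/H2O, 0 °C, slow addition of 19, argon, dim light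
Reagents that add atoms: none
Why: In the Cadiot–Chodkiewicz coupling the copper acetylide of 13 reacts with each bromoalkyne to form the two C5–C6 bonds and the unsymmetrical diynes. Hydroxylamine keeps copper monovalent and suppresses oxidative homocoupling, and a short, cold reaction should spare the esters and oxiranes.

Step 15
Reactants: 20 (2S)-3-[(4-methoxyphenyl)methoxy]propane-1,2-diyl bis{7-[(2S,3S)-3-[(4Z,6Z)-nona-4,6-dien-1-yl]oxiran-2-yl]hepta-4,6-diynoate}
Product: 21 (2S)-3-hydroxypropane-1,2-diyl bis{7-[(2S,3S)-3-[(4Z,6Z)-nona-4,6-dien-1-yl]oxiran-2-yl]hepta-4,6-diynoate}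
Conditions: DDQ, CH2Cl2/pH 7 phosphate buffer, 0 °C, short reaction time; rapid chromatography on boric-acid-treated silica
Reagents that add atoms: none
Why: DDQ oxidises the electron-rich 4-methoxybenzyl ether to an oxocarbenium ion that water hydrolyses (oxidative PMB cleavage). The neutral buffered medium should avoid 1,2 to 1,3 acyl migration, and a Z,Z diene reaches the s-cis conformation needed for cycloaddition to the quinone only with difficulty.

## Compound list

1 | 6-chlorohex-1-yne | C#CCCCCCl | starting material
2 | 6-chloro-1-iodohex-1-yne | ClCCCCC#CI | intermediate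
3 | (Z)-6-chloro-1-iodohex-1-ene | ClCCCC/C=C\I | intermediate
4 | (triisopropylsilyl)acetylene | C#C[Si](C(C)C)(C(C)C)C(C)C | starting material
5 | (Z)-(8-chlorooct-3-en-1-yn-1-yl)tri(propan-2-yl)silane | CC(C)[Si](C(C)C)(C(C)C)C#C/C=C\CCCCCl | intermediate
6 | {[(2S,3S)-3-(4-chlorobutyl)oxiran-2-yl]ethynyl}tri(propan-2-yl)silane | CC(C)[Si](C(C)C)(C(C)C)C#C[C@@H]1O[C@H]1CCCCCl | intermediate
7 | {[(2S,3S)-3-(4-iodobutyl)oxiran-2-yl]ethynyl}tri(propan-2-yl)silane | CC(C)[Si](C(C)C)(C(C)C)C#C[C@@H]1O[C@H]1CCCCI | intermediate
8 | triphenyl{4-[(2S,3S)-3-{[tri(propan-2-yl)silyl]ethynyl}oxiran-2-yl]butyl}phosphonium iodide | CC(C)[Si](C(C)C)(C(C)C)C#C[C@@H]1O[C@H]1CCCC[P+](c1ccccc1)(c1ccccc1)c1ccccc1.[I-] | intermediate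
9 | (Z)-pent-2-en-1-ol | CC/C=C\CO | starting material
10 | (Z)-pent-2-enal | CC/C=C\C=O | intermediate
11 | triphenyl{4-[(2S,3S)-3-{[tri(propan-2-yl)silyl]ethynyl}oxiran-2-yl]butylidene}phosphorane (ylide) | CC(C)[Si](C(C)C)(C(C)C)C#C[C@@H]1O[C@H]1CCCC=P(c1ccccc1)(c1ccccc1)c1ccccc1 | intermediate
12 | {[(2S,3S)-3-[(4Z,6Z)-nona-4,6-dien-1-yl]oxiran-2-yl]ethynyl}tri(propan-2-yl)silane | CC/C=C\C=C/CCC[C@@H]1O[C@H]1C#C[Si](C(C)C)(C(C)C)C(C)C | intermediate
13 | (2S,3S)-2-ethynyl-3-[(4Z,6Z)-nona-4,6-dien-1-yl]oxirane | CC/C=C\C=C/CCC[C@@H]1O[C@H]1C#C | intermediate
14 | (S)-solketal, [(4S)-2,2-dimethyl-1,3-dioxolan-4-yl]methanol | CC1(C)OC[C@H](CO)O1 | starting material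
15 | (4S)-4-{[(4-methoxyphenyl)methoxy]methyl}-2,2-dimethyl-1,3-dioxolane | CC1(C)OC[C@H](COCc2ccc(OC)cc2)O1 | intermediate
16 | (2R)-3-[(4-methoxyphenyl)methoxy]propane-1,2-diol | OC[C@H](COCc1ccc(OC)cc1)O | intermediate
17 | pent-4-ynoic acid | C#CCCC(=O)O | starting material
18 | 5-bromopent-4-ynoic acid | BrC#CCCC(=O)O | intermediate
19 | (2S)-3-[(4-methoxyphenyl)methoxy]propane-1,2-diyl bis(5-bromopent-4-ynoate) | BrC#CCCC(=O)OC[C@H](COCc1ccc(OC)cc1)OC(=O)CCC#CBr | intermediate
20 | (2S)-3-[(4-methoxyphenyl)methoxy]propane-1,2-diyl bis{7-[(2S,3S)-3-[(4Z,6Z)-nona-4,6-dien-1-yl]oxiran-2-yl]hepta-4,6-diynoate} | CC/C=C\C=C/CCC[C@@H]1O[C@H]1C#CC#CCCC(=O)OC[C@H](COCc2ccc(OC)cc2)OC(=O)CCC#CC#C[C@@H]1O[C@H]1CCC/C=C\C=C/CC | intermediate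
21 | (2S)-3-hydroxypropane-1,2-diyl bis{7-[(2S,3S)-3-[(4Z,6Z)-nona-4,6-dien-1-yl]oxiran-2-yl]hepta-4,6-diynoate} | CC/C=C\C=C/CCC[C@@H]1O[C@H]1C#CC#CCCC(=O)OC[C@H](CO)OC(=O)CCC#CC#C[C@@H]1O[C@H]1CCC/C=C\C=C/CC | target

## Step count and least certain steps

Total: 15 steps. Longest linear sequence: 10 steps (steps 1, 2, 3, 4, 5, 6, 8, 9, 14, 15, from 1 to 21).

**Step 4 (key step).** The most likely failure is incomplete funnelling: direct collapse of the radical competes with rotation and gives the cis epoxide alongside the trans one, and the enantiomeric purity of the trans product may be lower than needed. The sense of induction could be opposite to the one assigned, and a bulky silyl enyne may turn over slowly so that the catalyst bleaches. The fallback sets out from 1 and comes back at 6, and sets the oxirane by directed epoxidation of an allylic alcohol. Deprotonation of 1 with n-BuLi and addition to paraformaldehyde should give 7-chlorohept-2-yn-1-ol F1, and reduction with NaAlH2(OCH2CH2OMe)2 should give (E)-7-chlorohept-2-en-1-ol F2. Sharpless epoxidation with Ti(OiPr)4, L-(+)-diethyl tartrate and t-BuOOH over 4 Å sieves at −20 °C should give [(2S,3S)-3-(4-chlorobutyl)oxiran-2-yl]methanol F3. Dess–Martin oxidation should give (2R,3S)-3-(4-chlorobutyl)oxirane-2-carbaldehyde F4. Ohira–Bestmann homologation with dimethyl (1-diazo-2-oxopropyl)phosphonate and K2CO3 in MeOH should give (2S,3S)-2-(4-chlorobutyl)-3-ethynyloxirane F5. Deprotonation with LiN(SiMe3)2 and silylation with i-Pr3SiOTf at −78 °C then gives 6.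

**Step 8 (with step 6 before it).** The Z enal may isomerise to the E form before or during the coupling and erode the geometry at C15=C16. Selectivity at C13=C14 may be incomplete. The oxirane may be opened during phosphonium salt formation or by the ylide within the same molecule. The fallback sets out from 7 and comes back at 12, and replaces the Wittig step by olefination plus sp2–sp2 coupling. Oxidation of the iodide with trimethylamine N-oxide in DMSO at rt should give 4-[(2S,3S)-3-{[tri(propan-2-yl)silyl]ethynyl}oxiran-2-yl]butanal F6. Stork–Zhao olefination with (iodomethyl)triphenylphosphonium iodide and NaN(SiMe3)2 in THF at −78 °C should give the Z vinyl iodide {[(2S,3S)-3-[(4Z)-5-iodopent-4-en-1-yl]oxiran-2-yl]ethynyl}tri(propan-2-yl)silane F7. The partner tributyl[(1Z)-but-1-en-1-yl]stannane F8 is made by syn addition of an ethylcopper reagent (EtMgBr, CuBr·SMe2) to acetylene and quench with Bu3SnCl. Palladium-free coupling of F7 with F8, mediated by Cu(O2CC4H3S) (copper thiophene-2-carboxylate, monovalent copper) in NMP at 0 °C, forms C14–C15 with retention at both alkenes and gives 12. Palladium is avoided because zerovalent palladium can open alkynyl oxiranes.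

**Step 14.** The primary amine may attack the glycerol esters. The second coupling may stop short, leaving one bromoalkyne unreacted. Oxidative homocoupling may consume the valuable alkyne 13. The fallback sets out from 13 and 18 and comes back at 20, and makes each diyne on a monofunctional partner before esterification. Alkyne 13 is coupled with the free acid 18, present as its carboxylate and therefore immune to aminolysis, under the CuCl, NH2OH·HCl and n-BuNH2 conditions of step 14. This should give 7-[(2S,3S)-3-[(4Z,6Z)-nona-4,6-dien-1-yl]oxiran-2-yl]hepta-4,6-diynoic acid F9. Two equivalents of F9 are then esterified with diol 16 (DCC, DMAP, CH2Cl2, 0 °C) to give 20.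

**Step 15.** The quinone may attack the dienes, by hydride abstraction at the allylic positions C12 and C17 or by cycloaddition. An acyl group may migrate from O-2 to O-3 during cleavage or on silica. The fallback sets out from 19 and comes back at 21, and moves the oxidative cleavage to a stage with no diene and no oxirane. DDQ on 19 should give (2S)-3-hydroxypropane-1,2-diyl bis(5-bromopent-4-ynoate) F10. Immediate silylation with Et3SiOTf and 2,6-lutidine at −78 °C should give (2R)-3-[(triethylsilyl)oxy]propane-1,2-diyl bis(5-bromopent-4-ynoate) F11. Double coupling with 13 as in step 14 should give the silyl-protected diacylglycerol (2R)-3-[(triethylsilyl)oxy]propane-1,2-diyl bis{7-[(2S,3S)-3-[(4Z,6Z)-nona-4,6-dien-1-yl]oxiran-2-yl]hepta-4,6-diynoate} F12. Mild hydrolysis of the silyl ether (AcOH/THF/H2O, 0 °C to rt), under which acyl migration is slow, releases 21.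

## Further compounds

F1 | step 4 | 7-chlorohept-2-yn-1-ol | OCC#CCCCCCl
F2 | step 4 | (E)-7-chlorohept-2-en-1-ol | OC/C=C/CCCCCl
F3 | step 4 | [(2S,3S)-3-(4-chlorobutyl)oxiran-2-yl]methanol | OC[C@@H]1O[C@H]1CCCCCl
F4 | step 4 | (2R,3S)-3-(4-chlorobutyl)oxirane-2-carbaldehyde | O=C[C@@H]1O[C@H]1CCCCCl
F5 | step 4 | (2S,3S)-2-(4-chlorobutyl)-3-ethynyloxirane | C#C[C@@H]1O[C@H]1CCCCCl
F6 | step 8 | 4-[(2S,3S)-3-{[tri(propan-2-yl)silyl]ethynyl}oxiran-2-yl]butanal | CC(C)[Si](C(C)C)(C(C)C)C#C[C@@H]1O[C@H]1CCCC=O
F7 | step 8 | {[(2S,3S)-3-[(4Z)-5-iodopent-4-en-1-yl]oxiran-2-yl]ethynyl}tri(propan-2-yl)silane | CC(C)[Si](C(C)C)(C(C)C)C#C[C@@H]1O[C@H]1CCC/C=C\I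
F8 | step 8 | tributyl[(1Z)-but-1-en-1-yl]stannane | CC/C=C\[Sn](CCCC)(CCCC)CCCC
F9 | step 14 | 7-[(2S,3S)-3-[(4Z,6Z)-nona-4,6-dien-1-yl]oxiran-2-yl]hepta-4,6-diynoic acid | CC/C=C\C=C/CCC[C@@H]1O[C@H]1C#CC#CCCC(=O)O
F10 | step 15 | (2S)-3-hydroxypropane-1,2-diyl bis(5-bromopent-4-ynoate) | BrC#CCCC(=O)OC[C@H](CO)OC(=O)CCC#CBr
F11 | step 15 | (2R)-3-[(triethylsilyl)oxy]propane-1,2-diyl bis(5-bromopent-4-ynoate) | BrC#CCCC(=O)OC[C@H](CO[Si](CC)(CC)CC)OC(=O)CCC#CBr
F12 | step 15 | (2R)-3-[(triethylsilyl)oxy]propane-1,2-diyl bis{7-[(2S,3S)-3-[(4Z,6Z)-nona-4,6-dien-1-yl]oxiran-2-yl]hepta-4,6-diynoate} | CC/C=C\C=C/CCC[C@@H]1O[C@H]1C#CC#CCCC(=O)OC[C@H](CO[Si](CC)(CC)CC)OC(=O)CCC#CC#C[C@@H]1O[C@H]1CCC/C=C\C=C/CC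
A1 | alternative 1 | tert-butyldimethyl{[(2E,7Z,9Z)-dodeca-2,7,9-trien-1-yl]oxy}silane | CC/C=C\C=C/CCC/C=C/CO[Si](C)(C)C(C)(C)C
A2 | alternative 1 | lithium diethylcuprate | [Li+].CC[Cu-]CC
A3 | alternative 1 | acetylene | C#C
A4 | alternative 1 | lithium bis[(1Z,3Z)-hexa-1,3-dien-1-yl]cuprate | [Li+].CC/C=C\C=C/[Cu-]/C=C\C=C/CC
A5 | alternative 1 | tert-butyl{[(2E)-6-iodohex-2-en-1-yl]oxy}dimethylsilane | CC(C)(C)[Si](C)(C)OC/C=C/CCCI
A6 | alternative 2 | (2S)-3-[(4-methoxyphenyl)methoxy]propane-1,2-diyl bis{7-[(2S,3S)-3-[(4Z,6Z)-nona-4,6-dien-1-yl]oxiran-2-yl]hepta-4,6-diynoate} | CC/C=C\C=C/CCC[C@@H]1O[C@H]1C#CC#CCCC(=O)OC[C@H](COCc2ccc(OC)cc2)OC(=O)CCC#CC#C[C@@H]1O[C@H]1CCC/C=C\C=C/CC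
A7 | alternative 3 | trimethyl{[(2S,3S)-3-[(4Z,6Z)-nona-4,6-dien-1-yl]oxiran-2-yl]ethynyl}silane | CC/C=C\C=C/CCC[C@@H]1O[C@H]1C#C[Si](C)(C)C
A8 | alternative 3 | (2R,5R)-2,5-dimethyl-1-[3-(trimethylsilyl)prop-2-yn-1-yl]thiolan-1-ium trifluoromethanesulfonate | C[C@@H]1CC[C@@H](C)[S+]1CC#C[Si](C)(C)C.[O-]S(=O)(=O)C(F)(F)F
A9 | alternative 3 | (5Z,7Z)-deca-5,7-dienal | CC/C=C\C=C/CCCC=O
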